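## Structural features

The target 17 is bis(2,3,6-tribromo-4,5-dihydroxyphenyl)methane: two identical benzene rings joined through their C1 atoms by a single CH2 group. There is no further ring and no stereocentre, so no neighbouring stereocentres have to be related. Each ring is fully substituted: C1 carries the bridge, C2, C3 and C6 carry bromine, and C4 and C5 carry the two hydroxyls of a catechol. The fragile elements are the free catechols (oxidation to ortho-quinones by air under base or by halogenating agents), the doubly benzylic CH2 with its Ar–CH2 bonds (C1 is para to the C4 oxygen and open to ipso attack), and the six aryl bromides, which exclude organolithium and reducing steps once they are in place. The real difficulty is regiochemical: five heteroatom substituents must be placed around each C1 with no spare position for correction. The hardest part is the contiguous C2–Br/C3–Br pair wedged between the benzylic carbon and the C4 oxygen. The key step exploits exactly this pair: C2 and C3 are neighbouring ring atoms, so both C–Br bonds can be made across a C2–C3 aryne, whose position is set by a phenol oxygen on C2 and a silicon on C3. The third bromine (C6, ortho to the C5 oxygen) then occupies the only C–H left and can be added by ordinary electrophilic substitution.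

## Logic of the disconnections

17 to 15. The four phenolic O–H bonds are traced back to four O–CH3 bonds. Methyl ethers survive fluoride, organolithium, triflating and brominating conditions alike, and masking the catechols until the end removes the quinone problem from every earlier step. The gain is that all halogenation chemistry runs on a robust tetraether. The forward step must cleave four hindered aryl methyl ethers, some flanked by bromine, without touching six C–Br bonds or the bridge; a boron Lewis acid does this without redox chemistry.

15 to 14. The two C6–Br bonds are cut. C6 is the only ring carbon of 14 that still bears hydrogen and lies ortho to the C5 methoxy group, so there is no regiochemical choice. The forward step must substitute at C6 without ipso attack at C1 or reaction at the benzylic CH2; the two bromines already on each ring damp its nucleophilicity and help here.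

14 to 10 (key disconnection). In each ring the C2–Br and C3–Br bonds are cut together, which leads to a C2–C3 aryne and, behind it, to its bench-stable equivalent with a triflate on C2 and a trimethylsilyl group on C3. This turns the hardest substitution pattern into the question of where one oxygen sits, because the C2 oxygen of 10 comes from a phenol. Four C–Br bonds are removed in one operation and the symmetry is kept. The forward step must generate the aryne in the presence of a bromide nucleophile and a Br+ donor, and the Br+ donor must not cleave the C–Si bond first.

10 to 6. The C3–Si and O–S bonds are cut; C3 reverts to C–Br and the C2 oxygen to a free phenol. An ortho-bromophenol is the classical entry to an ortho-silylaryl triflate: O-silylation, bromine–lithium exchange and a 1,3 shift of silicon from O to C put silicon where bromine was, and the freed phenoxide is triflated. The gain is a precursor built only from C, H, O and Br. The demand is that exchange at both rings outruns deprotonation of the CH2 between the two aryl groups, hence very low temperature and the fast-migrating trimethylsilyl group.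

6 to 3 and 4. Both Ar–CH2 bonds are cut, giving two molecules of 3 and the one-carbon electrophile 4. C1 of each ring is ortho to the phenol oxygen and para to a methoxy group, and it is the only free position of 3 that is ortho or para to the hydroxyl, since bromine holds the other ortho position. The C3 bromine is therefore both the future site of silicon and a blocking group: attack can occur at one carbon only and the product cannot grow into oligomers. Bringing the bromine in from the start also avoids brominating an easily oxidised para-methoxyphenol between two oxygens after the bridge is in place. The forward step needs 2:1 stoichiometry and enough acid to ionise the intermediate benzylic alcohol.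

3 to 1. The phenol C–O bond is traced back to the C–CHO bond of 1, a commercial aldehyde in which bromine already sits between the formyl-bearing carbon and the first methoxy group. The forward step is an oxidative aryl migration, favoured by the para methoxy group.

## Other disconnections considered

Alternative 1: The cut runs through C3–C4 and C5–C6 of each ring. C4 and C5 with their oxygens come from diethyl oxalate A2, and the chain C3–C2–C1–C6 from an adipate unit of the tetraester A1, tetraethyl 3,3'-methylenebis(hexanedioate). In the forward key step an alkoxide base would condense the two α-carbons of each adipate unit with A2 in a twofold Claisen condensation, closing each six-membered 1,2-dione ring to give the bis(dioxocyclohexanedicarboxylate) A3.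
- In its favour: the reaction type is old and robust for simple adipates, uses cheap reagents with no cryogenic or fluoride-sensitive chemistry, and places the two oxygens on C4/C5 with no regiochemical question. On the reliability of the bond-forming reaction itself it is at least the equal of the aryne step.
- Against it here: A3 contains none of the six bromines and is two hydrogens per ring short of aromatic. Dehydrogenation, conversion of the ester-bearing carbons C3 and C6 into C–Br (hydrolysis and bromodecarboxylation) and a separate bromination at C2 would all have to follow. A1 is not commercial. In A1 the oxalate condensation competes with Dieckmann closures within one adipate unit (five-membered) and across the bridge (six-membered). The labile stereocentres of A3 disappear and are no burden.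
- Comparison: structurally it builds two carbocycles that the chosen plan buys as benzene rings. Mechanistically it is equilibrium-controlled carbonyl chemistry against kinetic trapping of a reactive intermediate. In step economy it is clearly behind: its key step forms four C–C bonds and no C–Br bond, whereas step 4 forms four of the six C–Br bonds and leaves two steps to 17.

Alternative 2: C3 is excised from each ring together with its bromine by cutting C2–C3 and C3–C4, which leaves a five-membered ring, the bis(silyloxy)cyclopentadiene A4, bis[3,4-bis(trimethylsilyloxy)cyclopenta-2,4-dien-1-yl]methane. Forward, dibromocarbene A5, made from a haloform and a bulky alkoxide, would cyclopropanate one enol ether double bond of each ring. Opening of the dibromocyclopropane with loss of bromide inserts C3–Br between C2 and C4, and tautomerisation would give the bis(bromocatechol) A6.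
- In its favour: carbene ring expansion of silyl enol ethers is a known reaction type, and C3 arrives already brominated next to the oxygen-bearing C4. The two enol ether double bonds of each ring are symmetry-related, so it does not matter which one reacts; in this indifference to regiochemistry it is the equal of the chosen step. Both open positions of A6 are to be brominated, so its completion needs no regiocontrol either.
- Against it: it delivers one bromine per ring, not two, and the electrophilic bromination still needed at C2 and C6 could have introduced the C3 bromine as well. A4 would be hard to make and keep, because 5-substituted cyclopentadienes shift hydrogen around the ring (moving the bridge relative to the oxygens) and dimerise. The alkoxide needed for A5 attacks silyl enol ethers, a second carbene addition is possible, and the catechol is set free under basic conditions that invite oxidation.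
- Comparison: structurally it constructs the arene by one-carbon insertion where the chosen plan uses an arene from the shelf. Mechanistically it is a carbene addition under strongly basic conditions against an aryne addition under nearly neutral fluoride conditions, the gentler choice for this oxygen-rich substrate. In step economy it is poorer, since the synthesis of A4 and the later bromination outweigh one bond-forming event per ring.

Alternative 3: Each benzene ring is cut at C1–C6 and C2–C3 into a four-carbon diene (C3 to C6) and a two-carbon alkyne (C1–C2). The diene is 2,5-dibromo-3,4-dimethoxythiophene 1,1-dioxide A7 and the bis-dienophile is 1,5-dibromopenta-1,4-diyne A8. Forward, two molecules of A7 would add to the two bromoalkyne units of A8 and each adduct would lose its SO2 bridge, closing both arenes and giving A9, which is the same compound as 15.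
- In its favour: on paper this is the most convergent plan. All six C–Br bonds, the four C–O bonds and the bridge would be in place after one operation, the diene is symmetrical so there is no regiochemical question, and only the ether cleavage would remain. In bonds formed per operation and in steps after the key step it is better than the chosen plan.
- Against it: A8 is a skipped diyne with a doubly propargylic CH2 between two 1-bromoalkynes. It should isomerise to allenic and conjugated isomers with traces of base or on heating, and it is a hazardous small haloalkyne. Halogenated thiophene dioxides are electron-poor dienes that react best with electron-rich or strained partners, which bromoalkynes are not, so forcing temperatures would be needed at which A7 should dimerise and A8 decompose. Oxidation of an electron-rich dialkoxythiophene to the sulfone A7 is itself uncertain.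
- Comparison: structurally it builds both rings de novo and reaches 15 directly, where the chosen plan needs steps 4 and 5. Mechanistically it relies on two electronically mismatched thermal cycloadditions, against a polar addition to an aryne whose reactivity is not in doubt and whose only issue is chemoselectivity. In step economy it is better if the cycloaddition works and worse once the preparation and handling of A7 and A8 are counted.

Key step: step 4

Remark on the chemistry: formaldehyde 4 is used as paraformaldehyde, which depolymerises to the monomer under the acidic conditions of step 2.

## Route

Step 1
Reactants: 1 2-bromo-3,4-dimethoxybenzaldehyde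
Product: 3 2-bromo-3,4-dimethoxyphenol, via aryl formate 2 (not isolated)
Conditions: mCPBA, CH2Cl2, 0 °C to rt; then KOH, MeOH/H2O, rt; HCl work-up
Reagents that add atoms: mCPBA, O=C(OO)c1cccc(Cl)c1
Why: Baeyer–Villiger (Dakin-type) oxidation; in the Criegee adduct the electron-rich aryl group (para methoxy) migrates in preference to hydride, and the formate 2 is saponified to the phenol, which fixes bromine ortho to the new hydroxyl.

Step 2
Reactants: 3 2-bromo-3,4-dimethoxyphenol (2 equiv); 4 formaldehyde
Product: 6 bis(3-bromo-2-hydroxy-4,5-dimethoxyphenyl)methane, via hydroxymethylphenol 5 (not isolated)
Conditions: (CH2O)n (0.5 equiv), H2SO4 (cat.), AcOH, 50 °C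
Reagents that add atoms: none
Why: Acid-catalysed phenol–formaldehyde condensation (Lederer–Manasse hydroxymethylation, then Friedel–Crafts alkylation of a second phenol by the ortho-hydroxybenzyl cation from 5). The only free position ortho or para to the hydroxyl of 3 is the one para to a methoxy group, so a single diarylmethane should form and cannot react on to oligomers.

Step 3
Reactants: 6 bis(3-bromo-2-hydroxy-4,5-dimethoxyphenyl)methane
Product: 10 bis[4,5-dimethoxy-2-(trifluoromethylsulfonyloxy)-3-(trimethylsilyl)phenyl]methane, via bis(silyl ether) 7 (not isolated), via bis(aryllithium) 8 (not isolated), via dilithium bis(phenoxide) 9 (not isolated)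
Conditions: HMDS, THF, reflux; evaporate; n-BuLi (2.2 equiv), THF, −100 to −78 °C; then Tf2O, −100 to −78 °C
Reagents that add atoms: hexamethyldisilazane, C[Si](C)(C)N[Si](C)(C)C; trifluoromethanesulfonic anhydride, O=S(=O)(OS(=O)(=O)C(F)(F)F)C(F)(F)F
Why: Standard one-pot conversion of an ortho-bromophenol into an ortho-silylaryl triflate: O-silylation, bromine–lithium exchange at C3 (faster at −100 °C than deprotonation of the diarylmethane CH2), retro-Brook 1,3 shift of silicon from oxygen to C3 driven by formation of the lithium phenoxide 9, and O-triflation.

Step 4
Reactants: 10 bis[4,5-dimethoxy-2-(trifluoromethylsulfonyloxy)-3-(trimethylsilyl)phenyl]methane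
Product: 14 bis(2,3-dibromo-4,5-dimethoxyphenyl)methane, via mono-aryne 11 (not isolated), via dibromide silyl triflate 12 (not isolated), via dibromide aryne 13 (not isolated)
Conditions: CsF, Bu4NBr, CBr4 (each in excess), MeCN, 0 °C to rt, slow addition of 10; aqueous work-up
Reagents that add atoms: tetrabutylammonium bromide, CCCC[N+](CCCC)(CCCC)CCCC.[Br-]; carbon tetrabromide, BrC(Br)(Br)Br
Why: Fluoride attacks the silicon on C3 of one ring and the incipient C3 carbanion expels triflate from C2, giving the C2–C3 aryne 11 (fluoride-induced 1,2-elimination of an ortho-silylaryl triflate). Bromide, present in large excess as its soluble tetrabutylammonium salt, adds to C2, the aryne carbon remote from the C4 methoxy group, so that the negative charge develops on C3 next to the inductively withdrawing C4–O bond. This carbanion is halophilic and should take Br+ from CBr4 faster than it is protonated or reverts, giving 12; the same sequence on the second ring passes through 13 to 14. The closest known reaction type is the vicinal dihalogenation of arynes by a halide and halonium-donor pair (formal insertion of an aryne into a halogen–halogen bond), here run twice in one molecule. No ring is closed and no stereocentre is created. Regioselectivity is not needed, since both aryne carbons end up bearing bromine whichever adds first. What is needed is chemoselectivity: the aryne forms only where silicon and triflate are vicinal, which the fluoride-labile C3–Si/C2–OTf pair secures while the methyl ethers and the CH2 bridge stay untouched, and the Br+ donor must not cleave the C–Si bond beforehand, which is why CBr4 is chosen and elemental bromine is not. Slow, heterogeneous release of fluoride from CsF keeps the aryne concentration low, so that capture by bromide should outrun reaction with the neighbouring ring or with a second aryne.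

Step 5
Reactants: 14 bis(2,3-dibromo-4,5-dimethoxyphenyl)methane
Product: 15 bis(2,3,6-tribromo-4,5-dimethoxyphenyl)methane
Conditions: Br2 (2.5 equiv), Fe powder (cat.), CH2Cl2, 0 °C to rt, dark
Reagents that add atoms: bromine, BrBr
Why: Electrophilic aromatic bromination with FeBr3 formed in the flask; C6 is the only C–H of each ring and is ortho to the C5 methoxy group, so no regiochemical choice exists, and exclusion of light suppresses radical bromination of the CH2 bridge.

Step 6
Reactants: 15 bis(2,3,6-tribromo-4,5-dimethoxyphenyl)methane
Product: 17 bis(2,3,6-tribromo-4,5-dihydroxyphenyl)methane, via bis(bromodioxaborole) 16 (not isolated)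
Conditions: BBr3 (excess), CH2Cl2, −78 °C to rt; then H2O
Reagents that add atoms: none
Why: Lewis-acid cleavage of aryl methyl ethers: boron coordinates each ether oxygen and bromide removes the methyl group by SN2, the catechol being held as the boron ester 16 until hydrolysis. The conditions are non-oxidising and leave the aryl bromides and the bridge alone.

## Compound list

1 | 2-bromo-3,4-dimethoxybenzaldehyde | COc1ccc(C=O)c(Br)c1OC | starting material
2 | 2-bromo-3,4-dimethoxyphenyl formate (formed in the flask, not isolated) | COc1ccc(OC=O)c(Br)c1OC | intermediate
3 | 2-bromo-3,4-dimethoxyphenol | COc1ccc(O)c(Br)c1OC | intermediate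
4 | formaldehyde (used as paraformaldehyde) | C=O | starting material
5 | 2-bromo-6-(hydroxymethyl)-3,4-dimethoxyphenol (formed in the flask, not isolated) | COc1cc(CO)c(O)c(Br)c1OC | intermediate
6 | bis(3-bromo-2-hydroxy-4,5-dimethoxyphenyl)methane | COc1cc(Cc2cc(OC)c(OC)c(Br)c2O)c(O)c(Br)c1OC | intermediate
7 | bis[3-bromo-4,5-dimethoxy-2-(trimethylsilyloxy)phenyl]methane (not isolated) | COc1cc(Cc2cc(OC)c(OC)c(Br)c2O[Si](C)(C)C)c(O[Si](C)(C)C)c(Br)c1OC | intermediate
8 | bis[3-lithio-4,5-dimethoxy-2-(trimethylsilyloxy)phenyl]methane (not isolated) | COc1cc(Cc2cc(OC)c(OC)c([Li])c2O[Si](C)(C)C)c(O[Si](C)(C)C)c([Li])c1OC | intermediate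
9 | dilithium salt of bis[2-hydroxy-4,5-dimethoxy-3-(trimethylsilyl)phenyl]methane (not isolated) | [Li+].[Li+].COc1cc(Cc2cc(OC)c(OC)c([Si](C)(C)C)c2[O-])c([O-])c([Si](C)(C)C)c1OC | intermediate
10 | bis[4,5-dimethoxy-2-(trifluoromethylsulfonyloxy)-3-(trimethylsilyl)phenyl]methane | COc1cc(Cc2cc(OC)c(OC)c([Si](C)(C)C)c2OS(=O)(=O)C(F)(F)F)c(OS(=O)(=O)C(F)(F)F)c([Si](C)(C)C)c1OC | intermediate
11 | [4,5-dimethoxy-2-(trifluoromethylsulfonyloxy)-3-(trimethylsilyl)phenyl](4,5-dimethoxy-2,3-didehydrophenyl)methane, aryne at C2–C3 of one ring (not isolated) | COC1=C(OC)C#CC(Cc2cc(OC)c(OC)c([Si](C)(C)C)c2OS(=O)(=O)C(F)(F)F)=C1 | intermediate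
12 | 2-[(2,3-dibromo-4,5-dimethoxyphenyl)methyl]-4,5-dimethoxy-6-(trimethylsilyl)phenyl trifluoromethanesulfonate (not isolated) | COc1cc(Cc2cc(OC)c(OC)c([Si](C)(C)C)c2OS(=O)(=O)C(F)(F)F)c(Br)c(Br)c1OC | intermediate
13 | (2,3-dibromo-4,5-dimethoxyphenyl)(4,5-dimethoxy-2,3-didehydrophenyl)methane, aryne at C2–C3 of the second ring (not isolated) | COC1=C(OC)C#CC(Cc2cc(OC)c(OC)c(Br)c2Br)=C1 | intermediate
14 | bis(2,3-dibromo-4,5-dimethoxyphenyl)methane | COc1cc(Cc2cc(OC)c(OC)c(Br)c2Br)c(Br)c(Br)c1OC | intermediate
15 | bis(2,3,6-tribromo-4,5-dimethoxyphenyl)methane | COc1c(OC)c(Br)c(Cc2c(Br)c(OC)c(OC)c(Br)c2Br)c(Br)c1Br | intermediate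
16 | bis(2,4,5,7-tetrabromo-1,3,2-benzodioxaborol-6-yl)methane (not isolated) | BrB1Oc2c(Br)c(Br)c(Cc3c(Br)c(Br)c4OB(Br)Oc4c3Br)c(Br)c2O1 | intermediate
17 | bis(2,3,6-tribromo-4,5-dihydroxyphenyl)methane | Oc1c(O)c(Br)c(Cc2c(Br)c(O)c(O)c(Br)c2Br)c(Br)c1Br | target

## Step count and least certain steps

Total step count: 6. Longest linear sequence: 6 steps (1 to 17).

Step 4 (key step).
- What may go wrong: the C3 carbanion may be protonated by acetonitrile or by the ammonium cation before it meets CBr4, giving hydrobromination in place of dibromination. Bromide addition may revert. Fluoride or the tribromomethyl anion may add to the aryne in competition with bromide. The aryne may be captured by the neighbouring electron-rich ring. Since the event must occur on both rings, any leak counts twice.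
- Fallback: the aryne is given up and all six C–Br bonds are made by electrophilic substitution. It sets out from 4: acid-catalysed condensation of 4 (as paraformaldehyde, H2SO4 cat., AcOH) with an excess of veratrole F1 should give bis(3,4-dimethoxyphenyl)methane F2 by substitution para to a methoxy group. Exhaustive bromination of F2 (Br2 in excess, Fe powder cat., CH2Cl2, dark) should fill all three free positions of each ring, so no regiochemical question arises. This rejoins the route at 15, and step 5 is then not needed.

Step 3.
- What may go wrong: the twofold bromine–lithium exchange and silyl migration may stop halfway in the crowded bis-system. Proton transfer from the doubly benzylic CH2 to the aryllithium would lead to loss of bromine without silylation. Alkylation by the 1-bromobutane formed is also possible.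
- Fallback: the silicon is installed on the monomer, where there is no benzylic CH2 and only one exchange per molecule. It sets out from 3: O-silylation (HMDS) gives (2-bromo-3,4-dimethoxyphenoxy)trimethylsilane F3; n-BuLi (THF, −100 °C), silyl shift and NH4Cl quench should give 3,4-dimethoxy-2-(trimethylsilyl)phenol F4. After deprotonation with EtMgBr in toluene, F4 should condense with 4 (0.5 equiv, reflux) ortho to oxygen under non-acidic conditions that spare the C–Si bond, giving bis[2-hydroxy-4,5-dimethoxy-3-(trimethylsilyl)phenyl]methane F5. Triflation (Tf2O, pyridine, CH2Cl2, 0 °C) rejoins the route at 10.

Step 2.
- What may go wrong: the hydroxybenzyl cation may attack the less activated position ortho to the methoxy group or the phenol oxygen, or the reaction may stall at the hydroxymethyl or dibenzyl ether stage.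
- Fallback: the bridge is built in defined 1:1 stages. It sets out from 3: ortho-formylation (MgCl2, Et3N, paraformaldehyde, MeCN, reflux; Casnati–Skattebøl) should give 3-bromo-2-hydroxy-4,5-dimethoxybenzaldehyde F6. Reduction with NaBH4 in MeOH gives 5, now isolated, and 5 is coupled with one further equivalent of 3 under catalytic acid (p-TsOH, CH2Cl2) through the ortho-quinone methide. This rejoins the route at 6.

Step 5.
- What may go wrong: ipso attack of the electrophile at C1 (para to the C4 oxygen) with loss of the benzyl group would break the bridge under the Lewis-acidic conditions. Radical bromination of the CH2 or incomplete substitution of the second ring is also possible.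
- Fallback: the order of the last two operations is reversed so that the final bromination needs no Lewis acid. It sets out from 14: BBr3 (CH2Cl2, −78 °C to rt) should give bis(2,3-dibromo-4,5-dihydroxyphenyl)methane F7. The free catechol is far more nucleophilic at C6 and should be brominated by Br2 (2 equiv) in AcOH at rt. This arrives directly at 17.

## Further compounds

F1 | step 4 | veratrole (1,2-dimethoxybenzene) | COc1ccccc1OC
F2 | step 4 | bis(3,4-dimethoxyphenyl)methane | COc1ccc(Cc2ccc(OC)c(OC)c2)cc1OC
F3 | step 3 | (2-bromo-3,4-dimethoxyphenoxy)trimethylsilane | COc1ccc(O[Si](C)(C)C)c(Br)c1OC
F4 | step 3 | 3,4-dimethoxy-2-(trimethylsilyl)phenol | COc1ccc(O)c([Si](C)(C)C)c1OC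
F5 | step 3 | bis[2-hydroxy-4,5-dimethoxy-3-(trimethylsilyl)phenyl]methane | COc1cc(Cc2cc(OC)c(OC)c([Si](C)(C)C)c2O)c(O)c([Si](C)(C)C)c1OC
F6 | step 2 | 3-bromo-2-hydroxy-4,5-dimethoxybenzaldehyde | COc1cc(C=O)c(O)c(Br)c1OC
F7 | step 5 | bis(2,3-dibromo-4,5-dihydroxyphenyl)methane | Oc1cc(Cc2cc(O)c(O)c(Br)c2Br)c(Br)c(Br)c1O
A1 | alternative 1 | tetraethyl 3,3'-methylenebis(hexanedioate) | CCOC(=O)CCC(CC(=O)OCC)CC(CCC(=O)OCC)CC(=O)OCC
A2 | alternative 1 | diethyl oxalate | CCOC(=O)C(=O)OCC
A3 | alternative 1 | methylenebis(diethyl 2,3-dioxocyclohexane-1,4-dicarboxylate), labile stereocentres unassigned | CCOC(=O)C1CC(CC2CC(C(=O)OCC)C(=O)C(=O)C2C(=O)OCC)C(C(=O)OCC)C(=O)C1=O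
A4 | alternative 2 | bis[3,4-bis(trimethylsilyloxy)cyclopenta-2,4-dien-1-yl]methane | C[Si](C)(C)OC1=CC(CC2C=C(O[Si](C)(C)C)C(O[Si](C)(C)C)=C2)C=C1O[Si](C)(C)C
A5 | alternative 2 | dibromocarbene | Br[C]Br
A6 | alternative 2 | bis(3-bromo-4,5-dihydroxyphenyl)methane | Oc1cc(Cc2cc(O)c(O)c(Br)c2)cc(Br)c1O
A7 | alternative 3 | 2,5-dibromo-3,4-dimethoxythiophene 1,1-dioxide | COC1=C(Br)S(=O)(=O)C(Br)=C1OC
A8 | alternative 3 | 1,5-dibromopenta-1,4-diyne | BrC#CCC#CBr
A9 | alternative 3 | bis(2,3,6-tribromo-4,5-dimethoxyphenyl)methane (identical with 15) | COc1c(OC)c(Br)c(Cc2c(Br)c(OC)c(OC)c(Br)c2Br)c(Br)c1Br
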